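**Retrosynthetic overview** (benzofuran numbering: O1, C2, C3, C3a, C4–C7, C7a)
1. 8 ⇒ 7 + prenyl bromide: cut the C3a–prenyl bond, so the last step is an alkylative dearomatisation of an already cyclised, enantioenriched dihydrobenzofuran, with C2 steering the prenyl group to the opposite face.
2. 7 ⇒ 6 ⇒ 5: cut the O1–C2 bond, an epoxide opening by the para-phenol oxygen; the epoxide comes from asymmetric epoxidation of one of the two equivalent prenyl groups of deoxyhumulone.
3. 5 ⇒ 3 + two prenyl bromide; 3 ⇒ phloroglucinol + isovaleryl chloride.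
4. Ring order: the carbocycle is bought as the phloroglucinol ring, the dihydrofuran ring is closed on the arene (step 3, sets C2), and the carbocycle is dearomatised last (step 4, sets C3a).

Assumption: the D-fructose-derived Shi ketone gives the (R)-epoxide of an ArCH2–CH=CMe2 unit, as it does for other trisubstituted alkenes; if the sense were reversed, the L-fructose-derived ketone would be used.

**Route**

Step 1
Reactants: 1 phloroglucinol; 2 isovaleryl chloride (1.05 equiv)
Product: 3 phlorisovalerophenone
Conditions: AlCl3 (3.5 equiv), PhNO2/CH2Cl2, 0 → 45 °C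
Reagents that add atoms: none
Why: Friedel–Crafts C-acylation of the very electron-rich triol, in which the first acyl group deactivates the ring so that mono-acylation is clean; no stereocentre is formed.

Step 2
Reactants: 3 phlorisovalerophenone; 4 prenyl bromide (2.1 equiv)
Product: 5 deoxyhumulone
Conditions: 10% aq KOH, 0 °C → rt
Reagents that add atoms: none
Why: C-alkylation of the phloroglucinol phenoxide with a soft allylic bromide in water, which favours carbon over oxygen and puts one prenyl group on each of the two free ring positions; no stereocentre is formed.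

Step 3
Reactants: 5 deoxyhumulone
Product: 7 1-[(2S)-4,6-dihydroxy-2-(2-hydroxypropan-2-yl)-7-(3-methylbut-2-en-1-yl)-2,3-dihydro-1-benzofuran-5-yl]-3-methylbutan-1-one, via deoxyhumulone (R)-monoepoxide 6 (not isolated)
Conditions: D-fructose-derived Shi ketone (30 mol%), Oxone (1.0 equiv), K2CO3, Bu4NHSO4 (cat), MeCN/DMM–aq Na2B4O7/EDTA (pH 10.5), 0 °C, then rt; unreacted 5 recovered
Reagents that add atoms: Oxone, active component potassium peroxymonosulfate KHSO5, [K+].[O-]S(=O)(=O)OO
Why: Shi asymmetric epoxidation (chiral dioxirane, spiro transition state) turns one of the two symmetry-equivalent prenyl alkenes into the (R)-epoxide, and at pH 10.5 the unchelated para-phenoxide (the most acidic OH) opens it in the same flask by 5-exo-tet SN2 attack at the secondary epoxide carbon with inversion, so that C2 of the new ring is (S); this epoxidation/phenol-cyclisation pair is how such rings are presumed to form in the plant, run here on the free polyphenol.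

Step 4
Reactants: 7 the (2S)-dihydrobenzofuran from step 3; 4 prenyl bromide (1.2 equiv)
Product: 8 (2S,3aS)-6-hydroxy-2-(2-hydroxypropan-2-yl)-5-(3-methylbutanoyl)-3a,7-bis(3-methylbut-2-en-1-yl)-3,3a-dihydro-1-benzofuran-4(2H)-one (target)
Conditions: NaOMe (2.2 equiv), MeOH, −10 → 0 °C
Reagents that add atoms: none
Why: Alkylative dearomatisation (the phenoxide C-prenylation that turns deoxyhumulone into lupulone) at C3a, which is ortho to O4 and para to O6 and whose change to sp3 relieves strain in the fused five-membered ring, with prenyl bromide approaching the flat arene anti to the bulky C2 hydroxyisopropyl group (1,3-induction across the five-membered ring), which sets the quaternary centre as (3aS), trans to that group.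

**Compound list**
1 | phloroglucinol (benzene-1,3,5-triol) | Oc1cc(O)cc(O)c1 | starting material
2 | isovaleryl chloride (3-methylbutanoyl chloride) | CC(C)CC(Cl)=O | starting material
3 | phlorisovalerophenone, 3-methyl-1-(2,4,6-trihydroxyphenyl)butan-1-one | CC(C)CC(=O)c1c(O)cc(O)cc1O | intermediate
4 | prenyl bromide (1-bromo-3-methylbut-2-ene) | CC(C)=CCBr | starting material
5 | deoxyhumulone, 3-methyl-1-[2,4,6-trihydroxy-3,5-bis(3-methylbut-2-en-1-yl)phenyl]butan-1-one | CC(C)CC(=O)c1c(O)c(CC=C(C)C)c(O)c(CC=C(C)C)c1O | intermediate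
6 | deoxyhumulone (R)-monoepoxide, formed in the flask in step 3: 1-[3-{[(2R)-3,3-dimethyloxiran-2-yl]methyl}-2,4,6-trihydroxy-5-(3-methylbut-2-en-1-yl)phenyl]-3-methylbutan-1-one | CC(C)CC(=O)c1c(O)c(C[C@H]2OC2(C)C)c(O)c(CC=C(C)C)c1O | intermediate
7 | 1-[(2S)-4,6-dihydroxy-2-(2-hydroxypropan-2-yl)-7-(3-methylbut-2-en-1-yl)-2,3-dihydro-1-benzofuran-5-yl]-3-methylbutan-1-one | CC(C)CC(=O)c1c(O)c2C[C@@H](C(C)(C)O)Oc2c(CC=C(C)C)c1O | intermediate
8 | (2S,3aS)-6-hydroxy-2-(2-hydroxypropan-2-yl)-5-(3-methylbutanoyl)-3a,7-bis(3-methylbut-2-en-1-yl)-3,3a-dihydro-1-benzofuran-4(2H)-one | CC(C)=CCC1=C2O[C@H](C(C)(C)O)C[C@]2(CC=C(C)C)C(=O)C(C(=O)CC(C)C)=C1O | target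

**Step count and risks**

Total step count: 4. Longest linear sequence: 4 steps (1 → 3 → 5 → 7 → 8).

Three steps most likely to fail:

Step 3. The dioxirane may oxidise the electron-rich phenoxide ring (humulone-type C-hydroxylation) instead of an alkene. Both prenyl groups may be epoxidised, and an ortho-OH may close the ring in place of the para-OH. The fallback sets out from 5 and comes back at 7; it masks the ring before oxidation. Ac2O/pyridine/DMAP converts 5 into deoxyhumulone triacetate F1. Shi epoxidation of this deactivated arene (same ketone, 1 equiv Oxone) gives the (R)-monoepoxide triacetate F2. K2CO3 in MeOH then removes the three acetates, and the phenoxide of 6 set free in the flask closes to 7.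

Step 4. Prenyl bromide may attack C7 (giving the geminal diprenyl isomer) or oxygen, and the facial bias of the remote C2 group may be modest. The fallback sets out from 5 and comes back at 8; it dearomatises before the ring is made. A third C-prenylation of 5 (4, NaOMe, MeOH) gives lupulone F3. Shi epoxidation of F3 with limiting Oxone forms, among other epoxides, the (6S)-geminal-prenyl (R)-epoxide F4. F4 closes in the flask through the C5 enol oxygen to 8. Here the quaternary centre is not controlled, so 8 must be separated by preparative HPLC from its C3a epimer and from the products of epoxidation at the other prenyl group.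

Step 2. The alkylation gives a statistical mixture of mono-, di- and tri-prenylated products, and 5 is air-sensitive in base. The fallback sets out from 3 and comes back at 7; it adds one prenyl group at a time and closes the ring in between. Mono-prenylation of excess 3 (4, aq KOH) gives 3-prenylphlorisovalerophenone F5. Shi epoxidation, now with a single alkene and so run to full conversion, gives the (R)-epoxide of the monoprenyl ketone F6. F6 closes in the flask to the C7-unsubstituted (2S)-dihydrobenzofuran F7. C-prenylation of F7 at its only free aromatic position (4, 1 equiv, aq KOH, 0 °C) gives 7.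

**Further compounds**
F1 | step 3 | deoxyhumulone triacetate, 2-(3-methylbutanoyl)-4,6-bis(3-methylbut-2-en-1-yl)benzene-1,3,5-triyl triacetate | CC(C)CC(=O)c1c(OC(C)=O)c(CC=C(C)C)c(OC(C)=O)c(CC=C(C)C)c1OC(C)=O
F2 | step 3 | (R)-monoepoxide triacetate, 2-{[(2R)-3,3-dimethyloxiran-2-yl]methyl}-4-(3-methylbut-2-en-1-yl)-6-(3-methylbutanoyl)benzene-1,3,5-triyl triacetate | CC(C)CC(=O)c1c(OC(C)=O)c(C[C@H]2OC2(C)C)c(OC(C)=O)c(CC=C(C)C)c1OC(C)=O
F3 | step 4 | lupulone, 3,5-dihydroxy-2-(3-methylbutanoyl)-4,6,6-tris(3-methylbut-2-en-1-yl)cyclohexa-2,4-dien-1-one | CC(C)CC(=O)C1=C(O)C(CC=C(C)C)=C(O)C(CC=C(C)C)(CC=C(C)C)C1=O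
F4 | step 4 | (6S)-6-{[(2R)-3,3-dimethyloxiran-2-yl]methyl}-3,5-dihydroxy-2-(3-methylbutanoyl)-4,6-bis(3-methylbut-2-en-1-yl)cyclohexa-2,4-dien-1-one | CC(C)=CCC1=C(O)[C@@](C[C@H]2OC2(C)C)(CC=C(C)C)C(=O)C(C(=O)CC(C)C)=C1O
F5 | step 2 | 3-prenylphlorisovalerophenone, 3-methyl-1-[2,4,6-trihydroxy-3-(3-methylbut-2-en-1-yl)phenyl]butan-1-one | CC(C)CC(=O)c1c(O)cc(O)c(CC=C(C)C)c1O
F6 | step 2 | 1-[3-{[(2R)-3,3-dimethyloxiran-2-yl]methyl}-2,4,6-trihydroxyphenyl]-3-methylbutan-1-one | CC(C)CC(=O)c1c(O)cc(O)c(C[C@H]2OC2(C)C)c1O
F7 | step 2 | 1-[(2S)-4,6-dihydroxy-2-(2-hydroxypropan-2-yl)-2,3-dihydro-1-benzofuran-5-yl]-3-methylbutan-1-one | CC(C)CC(=O)c1c(O)cc2O[C@H](C(C)(C)O)Cc2c1O
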